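The constants used here are those of an exercise; the rest is arithmetic.

This closed, stirred vessel holds a slurry: solid substrate must dissolve before it meets the reagent, yet the target that forms is attacked by the solid still waiting, so the thing to watch is how long the solid lasts.

solid substrate 0.50 M; reagent 1.00 equiv; time 6.0 min

    reagent → decomposition product (k1 = 5.3 × 10⁻⁶ s⁻¹)
    dissolved substrate + reagent → target (k2 = 0.062 L mol⁻¹ s⁻¹)
    solid substrate ⇌ dissolved substrate, rate k3*(cs3 - [dissolved substrate]) while solid is left; crystals form when [dissolved substrate] > cs3 (cs3 = 0.33 M, k3 = 0.0084 s⁻¹)
    solid product ⇌ target, rate k4*(cs4 - [target]) while solid is left; crystals form when [target] > cs4 (cs4 = 0.24 M, k4 = 0.38 s⁻¹)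
    solid substrate + target → side product (k5 = 0.15 L mol⁻¹ s⁻¹)

1. target and solid product together at 6.0 min, in percent of the solid substrate charged
2. concentration of dissolved substrate in solution at 6.0 min, in percent of saturation

- percent here means solid substrate units held: one side product counts as two
- what is said of target includes solid product
- solid substrate, solid product is a solid; its amount is given per volume of the solution
- at the start none of the solid substrate is in solution
- dissolved substrate means what is dissolved; the solid is not counted in it
- run time (flask): 6.0 min

I divide the target's loss constant on the charged solid, 4.50 min⁻¹, by the solid's clearing constant, its dissolution rate into an empty solution over its charge, 0.333 min⁻¹. Time drops out and leaves the attack number 13.5, how many target lifetimes fit into one lifetime of the solid. Because this stands far above one, early target is eaten, and dividing the target's rate by the solid's and integrating by hand, I find that one over the root of the number survives the solid, 27.2 % of the charge. To that I add the dissolved substrate at the balance of dissolution against charged reagent, 14.1 %, so I commit to 41.3 %, or 0.206 M, which stays under the target's solubility of 0.24 M, so I count no crystals. The rest is side product, which leaves 0.147 M of reagent spare; taking this as a pseudo-first-order partner after the solid's lifetime of 3.01 min, I reach 4.15 % of saturation.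

The forecast says 38 % and 3.6 %, both a little below mine, on the ground that “much of the substrate ends up as side product”.

The flask gives 39.7 % and 3.30 %.

At 1.26 min in this flask the target's half-life under attack by the solid is 0.30 min, shorter than my 3.01 min for clearing the solid by dissolution, the comparison that the attack number 13.5 makes on the charged solid, and side product stands at 58.2 % by 3.00 min and at 58.2 % at 6.00 min. With 0.20 M of solid substrate the attack number is 2.16, and that flask ends with 13.2 % as side product and 69.7 % as target.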